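**Retrosynthetic overview**
1. The SMILES encodes the all-cis (1S,2S,3R) tetralin, with the C1 aryl and both CH2OMe groups on one face. C1–H and C2–H are therefore added last, by syn-hydrogenation of a C1=C2 alkene under control of C3.
2. The C2 CH2OMe group is put on a trisubstituted 1-aryl-3,4-dihydronaphthalene by electrophilic methoxymethylation.
3. Ring B comes from a four-membered ring. A prochiral 1-aryl-3-(methoxymethyl)cyclobutanol undergoes an arylative two-carbon ring expansion with 4-bromoveratrole (C–C cleavage, C4–C4a bond, then C1–C8a bond). This step sets C3.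
4. The cyclobutanol comes from 3,4-dimethoxyphenyllithium and 3-(methoxymethyl)cyclobutanone. One aryl bromide, made from catechol, supplies both aromatic rings.
5. Ring order: rings A (fused) and C (pendant) are bought as catechol, and ring B is made from the cyclobutane.

Assumption: 3-(methoxymethyl)cyclobutan-1-one is taken as a purchasable catalogue ketone; locants C1–C4, C4a and C8a of the target are used for all precursors.

**Step 1**
Reactants: 1 catechol (benzene-1,2-diol)
Product: 2 veratrole (1,2-dimethoxybenzene)
Conditions: MeI (2.5 equiv), K2CO3, acetone, reflux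
Reagents that add atoms: iodomethane, CI
Why: Williamson ether synthesis, in which both phenoxides are alkylated cleanly by MeI under K2CO3 and no stereocentre is formed.

**Step 2**
Reactants: 2 veratrole
Product: 3 4-bromoveratrole (4-bromo-1,2-dimethoxybenzene)
Conditions: NBS (1.0 equiv), MeCN, 0 °C → rt
Reagents that add atoms: N-bromosuccinimide, O=C1CCC(=O)N1Br
Why: Electrophilic aromatic bromination, in which NBS in MeCN attacks veratrole only para to a methoxy group and stops at the monobromide.

**Step 3**
Reactants: 3 4-bromoveratrole; 4 3-(methoxymethyl)cyclobutan-1-one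
Product: 6 cis-1-(3,4-dimethoxyphenyl)-3-(methoxymethyl)cyclobutan-1-ol, via 3,4-dimethoxyphenyllithium 5 (not isolated)
Conditions: n-BuLi, THF, −78 °C; then 4, −78 → 0 °C; H2O
Reagents that add atoms: none
Why: Bromine–lithium exchange and 1,2-addition to a strained ketone, in which the aryl group enters anti to the 3-substituent of the puckered ring so that OH and CH2OMe end up cis (achiral, mirror plane through C1 and C3), and the minor trans isomer is removed by chromatography.

**Step 4**
Reactants: 6 cis-1-(3,4-dimethoxyphenyl)-3-(methoxymethyl)cyclobutan-1-ol; 3 4-bromoveratrole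
Product: 8 (3R)-1-(3,4-dimethoxyphenyl)-6,7-dimethoxy-3-(methoxymethyl)-3,4-dihydronaphthalene, via γ-aryl ketone 7 (not isolated)
Conditions: Pd(OAc)2 (5 mol %), 2-[2-(diphenylphosphino)ferrocenyl]-4-isopropyl-4,5-dihydrooxazole (10 mol %; the like diastereomer, as whichever enantiomer delivers (R)-7), Cs2CO3 (1.5 equiv), PhMe, 60 °C; filter; then TfOH (20 mol %), CH2Cl2/HFIP, 0 → 40 °C
Reagents that add atoms: none
Why: Proposed new method: an enantioselective arylative two-carbon ring expansion in which the aryl bromide acts as a C–Br/ortho-C–H linchpin stitched into the C1–C4 σ-bond of the four-membered ring: zerovalent palladium inserts into the C–Br bond of 3, carbonate converts 6 into the aryl palladium cyclobutanolate, the chiral P,N ligand selects one of the two enantiotopic C1–CH2 bonds in a strain-driven (about 26 kcal/mol) β-carbon elimination and so fixes C3 as R, C(sp3)–C(sp2) reductive elimination from the primary alkyl divalent palladium outruns β-hydride loss and gives 7, and the acid then closes ring B by attack of the new veratryl ring (position para to OMe) on the protonated ketone followed by E1 dehydration, which cannot touch C3; the closest known reaction types are the palladium-catalysed asymmetric γ-arylation of tert-cyclobutanols by C–C cleavage, the oxidative ring expansion of 1-arylcyclobutanols to 1-tetralones and the Bradsher-type cyclodehydration of 4-aryl ketones, whereas their merger into a cyclobutanol-to-dihydronaphthalene expansion and the alkoxymethyl-substituted prochiral ring are untested, and the ligand antipode that gives R has to be found by experiment.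

**Step 5**
Reactants: 8 (3R)-1-(3,4-dimethoxyphenyl)-6,7-dimethoxy-3-(methoxymethyl)-3,4-dihydronaphthalene
Product: 10 (3R)-1-(3,4-dimethoxyphenyl)-6,7-dimethoxy-2,3-bis(methoxymethyl)-3,4-dihydronaphthalene, via C1 chloride adduct 9 (not isolated)
Conditions: MOMCl (1.1 equiv), ZnCl2·OEt2 (10 mol %), CH2Cl2, −78 °C; then Et3N, −78 °C → rt
Reagents that add atoms: chloromethyl methyl ether, COCCl
Why: Lewis-acid-catalysed addition of an α-chloro ether to an electron-rich alkene (Prins-type alkoxymethylation) followed by loss of HCl, in which MeOCH2+ attacks C2 because that gives the doubly benzylic C1 cation, the diarylalkene is far more nucleophilic than the veratryl rings, the only β-hydrogen sits on C2 so that the tetrasubstituted alkene is the only elimination product, and C3 is untouched.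

**Step 6**
Reactants: 10 (3R)-1-(3,4-dimethoxyphenyl)-6,7-dimethoxy-2,3-bis(methoxymethyl)-3,4-dihydronaphthalene
Product: 11 (1S,2S,3R)-1-(3,4-dimethoxyphenyl)-6,7-dimethoxy-2,3-bis(methoxymethyl)-1,2,3,4-tetrahydronaphthalene
Conditions: H2 (20 bar), PtO2 (10 mol %), EtOAc, rt
Reagents that add atoms: none
Why: Heterogeneous syn-hydrogenation, in which allylic 1,2-strain against C2–CH2OMe forces C3–CH2OMe pseudo-axial, the alkene binds the metal by the opposite face and both hydrogens arrive there, so the C1 aryl and C2–CH2OMe end up cis to C3–CH2OMe (1S,2S), and platinum is chosen over palladium to limit allylic C–O hydrogenolysis and double-bond migration.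

**Compound list**
1 | catechol | Oc1ccccc1O | starting material
2 | veratrole | COc1ccccc1OC | intermediate
3 | 4-bromoveratrole | COc1ccc(Br)cc1OC | intermediate
4 | 3-(methoxymethyl)cyclobutan-1-one | COCC1CC(=O)C1 | starting material
5 | 3,4-dimethoxyphenyllithium | [Li]c1ccc(OC)c(OC)c1 | intermediate
6 | cis-1-(3,4-dimethoxyphenyl)-3-(methoxymethyl)cyclobutan-1-ol (OH cis to CH2OMe) | O[C@@]1(c2ccc(OC)c(OC)c2)C[C@@H](COC)C1 | intermediate
7 | (3R)-1,4-bis(3,4-dimethoxyphenyl)-3-(methoxymethyl)butan-1-one | COC[C@@H](CC(=O)c1ccc(OC)c(OC)c1)Cc1ccc(OC)c(OC)c1 | intermediate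
8 | (3R)-1-(3,4-dimethoxyphenyl)-6,7-dimethoxy-3-(methoxymethyl)-3,4-dihydronaphthalene | COC[C@@H]1Cc2cc(OC)c(OC)cc2C(c2ccc(OC)c(OC)c2)=C1 | intermediate
9 | (3R)-1-chloro-1-(3,4-dimethoxyphenyl)-6,7-dimethoxy-2,3-bis(methoxymethyl)-1,2,3,4-tetrahydronaphthalene (C1/C2 epimers, in equilibrium with its ion pair) | COC[C@@H]1Cc2cc(OC)c(OC)cc2C(Cl)(c2ccc(OC)c(OC)c2)C1COC | intermediate
10 | (3R)-1-(3,4-dimethoxyphenyl)-6,7-dimethoxy-2,3-bis(methoxymethyl)-3,4-dihydronaphthalene | COC[C@@H]1Cc2cc(OC)c(OC)cc2C(c2ccc(OC)c(OC)c2)=C1COC | intermediate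
11 | (1S,2S,3R)-1-(3,4-dimethoxyphenyl)-6,7-dimethoxy-2,3-bis(methoxymethyl)-1,2,3,4-tetrahydronaphthalene (all-cis) | COC[C@@H]1Cc2cc(OC)c(OC)cc2[C@H](c2ccc(OC)c(OC)c2)[C@@H]1COC | target

**Total step count:** 6. **Longest linear sequence:** 6 (1 → 2 → 3 → 6 → 8 → 10 → 11).

**Steps most likely to fail**

**Step 4 (proposed new step).** The risks are low enantioselection with a small, flexible CH2OMe group, β-hydride loss from the alkyl palladium, and a sluggish ring closure on the donor-deactivated ketone. The fallback uses known chemistry. It sets out from 4 and comes back at 7.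
- A catalytic asymmetric Baeyer–Villiger oxidation of 4 (Sc(OTf)3 with a chiral N,N'-dioxide ligand and mCPBA, or a cyclohexanone monooxygenase) gives (R)-4-(methoxymethyl)dihydrofuran-2(3H)-one F1.
- One equivalent of 5 at −78 °C opens the lactone to (3S)-1-(3,4-dimethoxyphenyl)-4-hydroxy-3-(methoxymethyl)butan-1-one F2.
- I2, PPh3 and imidazole convert F2 into (3R)-1-(3,4-dimethoxyphenyl)-4-iodo-3-(methoxymethyl)butan-1-one F3.
- Negishi coupling of F3 with 3,4-dimethoxyphenylzinc chloride F4 (from 5 and ZnCl2; Pd(OAc)2/SPhos) gives 7.
- Ketone 7 is isolated and cyclodehydrated to 8 with polyphosphoric acid.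

**Step 6.** The risks are allylic C–OMe hydrogenolysis, alkene migration that would erode C3, and low reactivity of the tetrasubstituted alkene.

**Step 5.** The risks are methoxymethylation of the aromatic rings, and Lewis-acid ionisation of the allylic ether in 10 with closure onto ring C. The fallback sets out from 8 and comes back at 10.
- Pyridinium tribromide brominates the alkene by addition–elimination to (3S by CIP, same spatial arrangement)-2-bromo-1-(3,4-dimethoxyphenyl)-6,7-dimethoxy-3-(methoxymethyl)-3,4-dihydronaphthalene F5.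
- Suzuki–Miyaura coupling with potassium (methoxymethyl)trifluoroborate (Pd(OAc)2, RuPhos, Cs2CO3, dioxane/H2O) gives 10 under basic conditions.

**Further compounds**
F1 | step 4 | (R)-4-(methoxymethyl)dihydrofuran-2(3H)-one | COC[C@H]1CC(=O)OC1
F2 | step 4 | (3S)-1-(3,4-dimethoxyphenyl)-4-hydroxy-3-(methoxymethyl)butan-1-one | COC[C@@H](CC(=O)c1ccc(OC)c(OC)c1)CO
F3 | step 4 | (3R)-1-(3,4-dimethoxyphenyl)-4-iodo-3-(methoxymethyl)butan-1-one | COC[C@@H](CC(=O)c1ccc(OC)c(OC)c1)CI
F4 | step 4 | 3,4-dimethoxyphenylzinc chloride | Cl[Zn]c1ccc(OC)c(OC)c1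
F5 | step 5 | (3S)-2-bromo-1-(3,4-dimethoxyphenyl)-6,7-dimethoxy-3-(methoxymethyl)-3,4-dihydronaphthalene | COC[C@@H]1Cc2cc(OC)c(OC)cc2C(c2ccc(OC)c(OC)c2)=C1Br
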